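## Retrosynthetic overview

1. Structural feature: ring A of the (2S)-flavanone carries oxygen on C5, C7 and C8 and hydrogen on C6, while C4a bears the C4 ketone and C8a the ring oxygen O1. C5–C6–C7–C8 is therefore a 1,1,3,4-tetraoxygenated butadiene, and C4a/C8a are the two alkyne carbons of an alkynyl ketone.
2. Ring C is opened at O1–C8a: palladium-catalysed aryl etherification of the C2 carbinol onto a C8a–Br bond, which leaves C2 untouched.
3. Ring A is cut at C4a–C5 and C8–C8a: Diels–Alder addition and aromatisation of 1,3,4-trimethoxy-1-(trimethylsilyloxy)butadiene with an (S)-β-silyloxy bromoalkynyl ketone, the bromine arriving on C8a.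
4. The ynone comes from a β-hydroxy Weinreb amide whose carbinol centre (future C2) is set by asymmetric transfer hydrogenation of a β-keto ester; the diene comes from methyl 4-methoxyacetoacetate.
5. Order of ring formation: ring B (bought), then ring A (step 8), then ring C (step 11).

Key step: step 8

Assumption: the target is read as the 2S enantiomer (O1 > aryl > C3 > H), and methyl 4-methoxyacetoacetate, ethyl 3-(3,4-dimethoxyphenyl)-3-oxopropanoate and ethynylmagnesium bromide are taken as bought; the β-keto ester replaces an aldehyde/acetate-aldol entry because the sense of the hydrogen transfer is secure.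

## Route

Step 1
Reactants: 1 methyl 4-methoxyacetoacetate (methyl 4-methoxy-3-oxobutanoate)
Product: 2 methyl (E)-3,4-dimethoxybut-2-enoate
Conditions: HC(OMe)3 (1.5 equiv), MeOH, H2SO4 (cat.), rt → 50 °C; distillation
Reagents that add atoms: trimethyl orthoformate, COC(OC)OC
Why: Acid-catalysed enol ether formation of a β-keto ester with an orthoformate (ketalisation, then loss of methanol) is the standard entry to 3-methoxy-2-enoates and should give the conjugated E isomer under thermodynamic control, with no stereocentre formed.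

Step 2
Reactants: 2 methyl (E)-3,4-dimethoxybut-2-enoate
Product: 4 (1E,3Z)-1,3,4-trimethoxy-1-(trimethylsilyloxy)buta-1,3-diene, via lithium dienolate 3 (not isolated)
Conditions: LDA (1.1 equiv, commercial solution), THF, −78 °C; then Me3SiCl, −78 → 0 °C; pentane, filtration, bulb-to-bulb distillation, used at once
Reagents that add atoms: chlorotrimethylsilane, C[Si](C)(C)Cl
Why: Kinetic γ-deprotonation of a 3-alkoxy-2-enoate by LDA and O-silylation of the dienolate is the established preparation of 1-alkoxy-1-silyloxy dienes (vinylogous ketene acetals of the Brassard type), the γ-methoxy group further acidifying the position that is deprotonated; the double-bond geometry is of no consequence because it is erased on aromatisation.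

Step 3
Reactants: 5 ethyl 3-(3,4-dimethoxyphenyl)-3-oxopropanoate
Product: 6 ethyl (S)-3-(3,4-dimethoxyphenyl)-3-hydroxypropanoate
Conditions: RuCl[(S,S)-TsDPEN](p-cymene) (1 mol%), HCO2H/Et3N (5:2), 40 °C
Reagents that add atoms: none
Why: Noyori–Ikariya asymmetric transfer hydrogenation of an aryl ketone, in which the (S,S)-TsDPEN ruthenium hydride delivers hydride to the carbonyl face fixed by the CH/π contact between the arene ligand and the veratryl ring, which for aryl ketones gives the (S)-carbinol (here O > aryl > CH2 > H), β-keto esters being a known substrate class.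

Step 4
Reactants: 6 ethyl (S)-3-(3,4-dimethoxyphenyl)-3-hydroxypropanoate
Product: 7 (S)-3-(3,4-dimethoxyphenyl)-3-hydroxy-N-methoxy-N-methylpropanamide
Conditions: MeNHOMe·HCl (2.5 equiv), iPrMgCl (6 equiv), THF, −20 → 0 °C; aq. NH4Cl
Reagents that add atoms: N,O-dimethylhydroxylamine hydrochloride, CNOC.Cl
Why: Weinreb amide formation directly from the ester with the chloromagnesium amide of N,O-dimethylhydroxylamine, the hydroxyl being carried as its magnesium alkoxide, which cannot undergo β-elimination, so the stereocentre is not involved.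

Step 5
Reactants: 7 (S)-3-(3,4-dimethoxyphenyl)-3-hydroxy-N-methoxy-N-methylpropanamide
Product: 8 (S)-3-(tert-butyldimethylsilyloxy)-3-(3,4-dimethoxyphenyl)-N-methoxy-N-methylpropanamide
Conditions: TBSCl (1.3 equiv), imidazole (2.5 equiv), DMF, rt
Reagents that add atoms: tert-butyldimethylsilyl chloride, CC(C)(C)[Si](C)(C)Cl
Why: Standard imidazole-promoted silylation of a secondary benzylic alcohol (Corey conditions), which occurs at oxygen and leaves the configuration unchanged.

Step 6
Reactants: 8 (S)-3-(tert-butyldimethylsilyloxy)-3-(3,4-dimethoxyphenyl)-N-methoxy-N-methylpropanamide; 9 ethynylmagnesium bromide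
Product: 10 (S)-5-(tert-butyldimethylsilyloxy)-5-(3,4-dimethoxyphenyl)pent-1-yn-3-one
Conditions: 9 (0.5 M in THF, 3 equiv), THF, 0 °C; inverse quench into cold aq. NaHSO4
Reagents that add atoms: none
Why: Weinreb ketone synthesis, in which the chelated tetrahedral adduct prevents over-addition and collapses only on the cold acidic inverse quench, which also protonates the liberated amine before it can add to the ynone.

Step 7
Reactants: 10 (S)-5-(tert-butyldimethylsilyloxy)-5-(3,4-dimethoxyphenyl)pent-1-yn-3-one
Product: 11 (S)-1-bromo-5-(tert-butyldimethylsilyloxy)-5-(3,4-dimethoxyphenyl)pent-1-yn-3-one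
Conditions: NBS (1.1 equiv), AgNO3 (10 mol%), acetone, rt, dark; used promptly
Reagents that add atoms: N-bromosuccinimide, O=C1CCC(=O)N1Br
Why: Silver-catalysed bromination of a terminal alkyne with NBS through the silver acetylide, a reaction known for terminal ynones and for alkynes bearing methoxyarenes, which should be faster than nuclear bromination of the veratryl ring.

Step 8
Reactants: 4 (1E,3Z)-1,3,4-trimethoxy-1-(trimethylsilyloxy)buta-1,3-diene; 11 (S)-1-bromo-5-(tert-butyldimethylsilyloxy)-5-(3,4-dimethoxyphenyl)pent-1-yn-3-one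
Product: 14 (S)-1-(2-bromo-6-hydroxy-3,4-dimethoxyphenyl)-3-(tert-butyldimethylsilyloxy)-3-(3,4-dimethoxyphenyl)propan-1-one, via cyclohexadiene cycloadduct 12 (not isolated), via aryl trimethylsilyl ether 13 (not isolated)
Conditions: 4 (2.5 equiv), toluene, −40 °C → rt; then 10% aq. citric acid, THF, 0 °C → rt
Reagents that add atoms: none
Why: The diene is a vinylogous ketene acetal whose terminal carbon (future C8) is its nucleophilic end, so it should bond to the β-carbon of the ynone (future C8a, carrying bromine) while the acetal carbon (future C5) bonds to the α-carbon (C4a), either in a concerted asynchronous [4+2] cycloaddition or, at the stepwise limit, by Mukaiyama–Michael addition followed by 6-exo-trig attack of the allenolate α-carbon on the silyloxy oxocarbenium carbon, giving cyclohexa-1,4-diene 12. Mild acid then ionises the mixed acetal at C5, methanol and the C8 hydrogen are lost to give the aromatic silyl ether 13, and this is hydrolysed to phenol 14. The closest known reaction type is the Diels–Alder/aromatisation of 1-alkoxy-1-silyloxy dienes (Brassard and Chan dienes) with acetylenic ketones, together with the use of 3-bromopropiolates as dienophiles. Ring A is thus closed as a six-membered carbocycle in a [4+2] mode, both new bonds (C4a–C5 and C8–C8a) coming from the diene termini, and no stereocentre is created, the two sp3 ring carbons of 12 being erased on aromatisation and C2 remaining a spectator. The selectivity needed is regiochemical, and it is secured by the three oxygen donors at C5 and C7 that make C8 the electron-rich terminus and by the carbonyl polarisation that makes the bromine-bearing carbon the electrophilic one. Neutral, base-free conditions in a non-polar solvent are chosen to disfavour ionic addition–elimination at the C–Br bond and E1cB loss of the silyloxy group.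

Step 9
Reactants: 14 (S)-1-(2-bromo-6-hydroxy-3,4-dimethoxyphenyl)-3-(tert-butyldimethylsilyloxy)-3-(3,4-dimethoxyphenyl)propan-1-one
Product: 15 (S)-1-(2-bromo-3,4,6-trimethoxyphenyl)-3-(tert-butyldimethylsilyloxy)-3-(3,4-dimethoxyphenyl)propan-1-one
Conditions: MeI (3 equiv), K2CO3 (2 equiv), acetone, rt → 40 °C
Reagents that add atoms: iodomethane, CI
Why: Williamson methylation of the C5 phenol under weak carbonate base, the doubly ortho-substituted aryl ketone being twisted out of conjugation so that its α-hydrogens are too weakly acidic for E1cB loss of silyloxide, and any C5 methyl ether formed in step 8 by loss of trimethylsilanol in place of methanol being this same compound.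

Step 10
Reactants: 15 (S)-1-(2-bromo-3,4,6-trimethoxyphenyl)-3-(tert-butyldimethylsilyloxy)-3-(3,4-dimethoxyphenyl)propan-1-one
Product: 16 (S)-1-(2-bromo-3,4,6-trimethoxyphenyl)-3-(3,4-dimethoxyphenyl)-3-hydroxypropan-1-one
Conditions: HF·pyridine, pyridine, THF, 0 °C → rt
Reagents that add atoms: none
Why: Fluoride-mediated silyl ether cleavage with pyridine-buffered HF, which is neither basic enough for retro-aldol or E1cB reactions nor acidic enough to ionise the electron-rich benzylic C–O bond, so the carbinol keeps its S configuration.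

Step 11
Reactants: 16 (S)-1-(2-bromo-3,4,6-trimethoxyphenyl)-3-(3,4-dimethoxyphenyl)-3-hydroxypropan-1-one
Product: 17 (2S)-2-(3,4-dimethoxyphenyl)-5,7,8-trimethoxy-2,3-dihydro-4H-chromen-4-one
Conditions: Pd(OAc)2 (5 mol%), 2-(di-tert-butylphosphino)-1,1'-binaphthyl (6 mol%), K3PO4 (2 equiv), toluene, 65 °C
Reagents that add atoms: none
Why: Palladium-catalysed intramolecular C–O coupling of a secondary alcohol with an aryl bromide (Buchwald–Hartwig etherification), in which zerovalent palladium inserts into the C8a–Br bond and the bulky di-tert-butyl biaryl phosphine favours C–O reductive elimination from the seven-membered palladacycle over β-hydride elimination, closing ring C as the six-membered chromanone without touching the O–C2 bond, so C2 stays S.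

## Compound list

1 | methyl 4-methoxyacetoacetate (methyl 4-methoxy-3-oxobutanoate) | COCC(=O)CC(=O)OC | starting material
2 | methyl (E)-3,4-dimethoxybut-2-enoate | COC/C(OC)=C\C(=O)OC | intermediate
3 | lithium 1,3,4-trimethoxybuta-1,3-dien-1-olate (dienolate of 2) | [Li+].CO/C=C(OC)/C=C(\OC)[O-] | intermediate (not isolated)
4 | (1E,3Z)-1,3,4-trimethoxy-1-(trimethylsilyloxy)buta-1,3-diene | CO/C=C(OC)/C=C(\OC)O[Si](C)(C)C | intermediate
5 | ethyl 3-(3,4-dimethoxyphenyl)-3-oxopropanoate | CCOC(=O)CC(=O)c1ccc(OC)c(OC)c1 | starting material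
6 | ethyl (S)-3-(3,4-dimethoxyphenyl)-3-hydroxypropanoate | COc1ccc([C@@H](O)CC(=O)OCC)cc1OC | intermediate
7 | (S)-3-(3,4-dimethoxyphenyl)-3-hydroxy-N-methoxy-N-methylpropanamide | COc1ccc([C@@H](O)CC(=O)N(C)OC)cc1OC | intermediate
8 | (S)-3-(tert-butyldimethylsilyloxy)-3-(3,4-dimethoxyphenyl)-N-methoxy-N-methylpropanamide | COc1ccc([C@@H](O[Si](C)(C)C(C)(C)C)CC(=O)N(C)OC)cc1OC | intermediate
9 | ethynylmagnesium bromide | C#C[Mg]Br | starting material
10 | (S)-5-(tert-butyldimethylsilyloxy)-5-(3,4-dimethoxyphenyl)pent-1-yn-3-one | COc1ccc([C@@H](O[Si](C)(C)C(C)(C)C)CC(=O)C#C)cc1OC | intermediate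
11 | (S)-1-bromo-5-(tert-butyldimethylsilyloxy)-5-(3,4-dimethoxyphenyl)pent-1-yn-3-one | COc1ccc([C@@H](O[Si](C)(C)C(C)(C)C)CC(=O)C#CBr)cc1OC | intermediate
12 | (S)-1-[2-bromo-3,4,6-trimethoxy-6-(trimethylsilyloxy)cyclohexa-1,4-dien-1-yl]-3-(tert-butyldimethylsilyloxy)-3-(3,4-dimethoxyphenyl)propan-1-one (mixture of ring diastereomers) | COc1ccc([C@@H](O[Si](C)(C)C(C)(C)C)CC(=O)C2=C(Br)C(OC)C(OC)=CC2(OC)O[Si](C)(C)C)cc1OC | intermediate (not isolated)
13 | (S)-1-[2-bromo-3,4-dimethoxy-6-(trimethylsilyloxy)phenyl]-3-(tert-butyldimethylsilyloxy)-3-(3,4-dimethoxyphenyl)propan-1-one | COc1ccc([C@@H](O[Si](C)(C)C(C)(C)C)CC(=O)c2c(O[Si](C)(C)C)cc(OC)c(OC)c2Br)cc1OC | intermediate (not isolated)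
14 | (S)-1-(2-bromo-6-hydroxy-3,4-dimethoxyphenyl)-3-(tert-butyldimethylsilyloxy)-3-(3,4-dimethoxyphenyl)propan-1-one | COc1ccc([C@@H](O[Si](C)(C)C(C)(C)C)CC(=O)c2c(O)cc(OC)c(OC)c2Br)cc1OC | intermediate
15 | (S)-1-(2-bromo-3,4,6-trimethoxyphenyl)-3-(tert-butyldimethylsilyloxy)-3-(3,4-dimethoxyphenyl)propan-1-one | COc1ccc([C@@H](O[Si](C)(C)C(C)(C)C)CC(=O)c2c(OC)cc(OC)c(OC)c2Br)cc1OC | intermediate
16 | (S)-1-(2-bromo-3,4,6-trimethoxyphenyl)-3-(3,4-dimethoxyphenyl)-3-hydroxypropan-1-one | COc1ccc([C@@H](O)CC(=O)c2c(OC)cc(OC)c(OC)c2Br)cc1OC | intermediate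
17 | (2S)-2-(3,4-dimethoxyphenyl)-5,7,8-trimethoxy-2,3-dihydro-4H-chromen-4-one | COc1ccc([C@@H]2CC(=O)c3c(OC)cc(OC)c(OC)c3O2)cc1OC | target

## Step count and risks

Total step count: 11. Longest linear sequence: 9 steps (steps 3 to 11, from compound 5); the diene branch (steps 1 and 2) joins at step 8.

Steps most likely to fail:

1. Step 8 (benzannulation). The strongly nucleophilic diene may react with the bromoalkyne by addition–elimination (net displacement of bromide) or by attack at bromine, or the first-formed Michael adduct may not close, so that no brominated arene is formed. Acid during aromatisation could also let the new C5 phenol displace the benzylic silyloxy group. The fallback carries C8a through the benzannulation as a carbon–tin bond and introduces bromine afterwards. It sets out from Weinreb amide 8 and diene 4. Lithium (tributylstannyl)acetylide (ethynyltributylstannane, LDA, THF, −78 °C) added to 8 should give (S)-5-(tert-butyldimethylsilyloxy)-5-(3,4-dimethoxyphenyl)-1-(tributylstannyl)pent-1-yn-3-one F1. F1 and diene 4 (toluene, rt → 60 °C) should give the stannylated cyclohexadiene cycloadduct F2. On buffered work-up (pyridinium p-toluenesulfonate, wet CH2Cl2, 0 °C) F2 should lose methanol to the aryl trimethylsilyl ether F3, which is hydrolysed to the stannyl phenol (S)-3-(tert-butyldimethylsilyloxy)-3-(3,4-dimethoxyphenyl)-1-[6-hydroxy-3,4-dimethoxy-2-(tributylstannyl)phenyl]propan-1-one F4. Ipso-bromodestannylation of F4 with NBS (1.0 equiv, CH2Cl2, −78 °C), which is expected to outrun bromination at C6–H, returns to the route at phenol 14.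

2. Step 11 (ring C closure). The palladium alkoxide may undergo β-hydride elimination (oxidising the carbinol and reducing the C–Br bond). The base may cause retro-aldol cleavage or dehydration of the β-hydroxy ketone. The flavanone may also lose enantiomeric purity by base-induced ring opening to the 2'-hydroxychalcone and reclosure. The fallback keeps C4 at the alcohol oxidation level during ring closure and sets out from 16. Evans–Saksena anti-reduction (Me4NBH(OAc)3, AcOH/MeCN, −20 °C) should give (1S,3S)-1-(2-bromo-3,4,6-trimethoxyphenyl)-3-(3,4-dimethoxyphenyl)propane-1,3-diol F5. The same palladium-catalysed etherification (Pd(OAc)2, 2-(di-tert-butylphosphino)-1,1'-binaphthyl, K3PO4, toluene, 65 °C) can only close the six-membered ring through the C2 hydroxyl, and should give (2S,4S)-2-(3,4-dimethoxyphenyl)-5,7,8-trimethoxy-3,4-dihydro-2H-chromen-4-ol F6. Oxidation of F6 with Dess–Martin periodinane (NaHCO3, CH2Cl2, rt), under non-basic conditions, comes back to the route at target 17.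

3. Step 2 (diene generation). Deprotonation may be incomplete or occur at the wrong site, silylation may take place on carbon, and the very electron-rich diene may hydrolyse during isolation. Any of these leaves no competent partner for step 8. The fallback carries the C7 oxygen as a silyl enol ether in a Chan-type bis(silyloxy)diene and methylates both phenols afterwards; it sets out from keto ester 1 and uses bromoalkynone 11. Me3SiCl/Et3N (toluene, rt) should give methyl (Z)-4-methoxy-3-(trimethylsilyloxy)but-2-enoate F7. LDA (THF, −78 °C) then Me3SiCl should give (1E,3Z)-1,4-dimethoxy-1,3-bis(trimethylsilyloxy)buta-1,3-diene F8. F8 and 11 (toluene, −40 °C → rt) should give the cycloadduct F9, which on the citric acid work-up loses methanol to the aryl bis(trimethylsilyl) ether F10 and is hydrolysed to the resorcinol (S)-1-(2-bromo-4,6-dihydroxy-3-methoxyphenyl)-3-(tert-butyldimethylsilyloxy)-3-(3,4-dimethoxyphenyl)propan-1-one F11. Double methylation of F11 (MeI in excess, K2CO3, acetone) comes back to the route at 15.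

## Further compounds

F1 | step 8 | (S)-5-(tert-butyldimethylsilyloxy)-5-(3,4-dimethoxyphenyl)-1-(tributylstannyl)pent-1-yn-3-one | COc1ccc([C@@H](O[Si](C)(C)C(C)(C)C)CC(=O)C#C[Sn](CCCC)(CCCC)CCCC)cc1OC
F2 | step 8 | (S)-3-(tert-butyldimethylsilyloxy)-3-(3,4-dimethoxyphenyl)-1-[3,4,6-trimethoxy-2-(tributylstannyl)-6-(trimethylsilyloxy)cyclohexa-1,4-dien-1-yl]propan-1-one | COc1ccc([C@@H](O[Si](C)(C)C(C)(C)C)CC(=O)C2=C([Sn](CCCC)(CCCC)CCCC)C(OC)C(OC)=CC2(OC)O[Si](C)(C)C)cc1OC
F3 | step 8 | (S)-3-(tert-butyldimethylsilyloxy)-3-(3,4-dimethoxyphenyl)-1-[3,4-dimethoxy-2-(tributylstannyl)-6-(trimethylsilyloxy)phenyl]propan-1-one | COc1ccc([C@@H](O[Si](C)(C)C(C)(C)C)CC(=O)c2c(O[Si](C)(C)C)cc(OC)c(OC)c2[Sn](CCCC)(CCCC)CCCC)cc1OC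
F4 | step 8 | (S)-3-(tert-butyldimethylsilyloxy)-3-(3,4-dimethoxyphenyl)-1-[6-hydroxy-3,4-dimethoxy-2-(tributylstannyl)phenyl]propan-1-one | COc1ccc([C@@H](O[Si](C)(C)C(C)(C)C)CC(=O)c2c(O)cc(OC)c(OC)c2[Sn](CCCC)(CCCC)CCCC)cc1OC
F5 | step 11 | (1S,3S)-1-(2-bromo-3,4,6-trimethoxyphenyl)-3-(3,4-dimethoxyphenyl)propane-1,3-diol | COc1ccc([C@@H](O)C[C@H](O)c2c(OC)cc(OC)c(OC)c2Br)cc1OC
F6 | step 11 | (2S,4S)-2-(3,4-dimethoxyphenyl)-5,7,8-trimethoxy-3,4-dihydro-2H-chromen-4-ol | COc1ccc([C@@H]2C[C@H](O)c3c(OC)cc(OC)c(OC)c3O2)cc1OC
F7 | step 2 | methyl (Z)-4-methoxy-3-(trimethylsilyloxy)but-2-enoate | COC/C(O[Si](C)(C)C)=C/C(=O)OC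
F8 | step 2 | (1E,3Z)-1,4-dimethoxy-1,3-bis(trimethylsilyloxy)buta-1,3-diene | CO/C=C(O[Si](C)(C)C)/C=C(\OC)O[Si](C)(C)C
F9 | step 2 | (S)-1-[2-bromo-3,6-dimethoxy-4,6-bis(trimethylsilyloxy)cyclohexa-1,4-dien-1-yl]-3-(tert-butyldimethylsilyloxy)-3-(3,4-dimethoxyphenyl)propan-1-one | COc1ccc([C@@H](O[Si](C)(C)C(C)(C)C)CC(=O)C2=C(Br)C(OC)C(O[Si](C)(C)C)=CC2(OC)O[Si](C)(C)C)cc1OC
F10 | step 2 | (S)-1-[2-bromo-3-methoxy-4,6-bis(trimethylsilyloxy)phenyl]-3-(tert-butyldimethylsilyloxy)-3-(3,4-dimethoxyphenyl)propan-1-one | COc1ccc([C@@H](O[Si](C)(C)C(C)(C)C)CC(=O)c2c(O[Si](C)(C)C)cc(O[Si](C)(C)C)c(OC)c2Br)cc1OC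
F11 | step 2 | (S)-1-(2-bromo-4,6-dihydroxy-3-methoxyphenyl)-3-(tert-butyldimethylsilyloxy)-3-(3,4-dimethoxyphenyl)propan-1-one | COc1ccc([C@@H](O[Si](C)(C)C(C)(C)C)CC(=O)c2c(O)cc(O)c(OC)c2Br)cc1OC
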